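## Retrosynthetic overview
1. Schisandrone comes from hydrogenolysis of the 7-O-benzyl tetralone. The tetralone ring is formed last by intramolecular Friedel–Crafts cyclialkylation (C4–C4a bond) of a γ-hydroxy aryl ketone. This step sets C4 trans to the 3-Me.
2. The γ-hydroxy ketone comes from an aryllithium adding to a Weinreb amide (forming C1–aryl). The 3,4-dimethoxyphenyl group is introduced by Grignard addition to an α-branched aldehyde.
3. The aldehyde–Weinreb amide comes from the cis-3,4-dimethyl-γ-butyrolactone by Weinreb ring-opening and oxidation.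
4. The cis-lactone, which carries both methyl stereocenters (C2 and C3), comes from the proposed asymmetric hydrogenation of 3,4-dimethylbutenolide.

**Assumptions:**
- The target is (2S,3S,4R), as encoded in the SMILES.
- The ligand enantiomer in Step 1 is chosen to give (3S,4R)-2.
- 3,4-Dimethylfuran-2(5H)-one is commercial (otherwise it is one NaBH4 step from 2,3-dimethylmaleic anhydride).
- The C4 carbinol configuration in 6 and 9 is irrelevant because both epimers ionize to the same cation in Step 7.

## Route

**Step 1**
Reactants: 1, 3,4-dimethylfuran-2(5H)-one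
Product: 2, (3S,4R)-3,4-dimethyloxolan-2-one (cis)
Conditions: [Ir(cod)(L*)]BArF (1 mol %, L* = chiral phosphine–oxazoline), H2 (80 bar), CH2Cl2, 40 °C, 24 h
Reagents that add atoms: hydrogen, [H][H]
Why: Proposed new method: the cationic Ir–P,N hydride is weakly directed by the lactone C=O, and suprafacial delivery of two H atoms to one enantioface of the all-alkyl tetrasubstituted C=C sets both methyl stereocenters cis and enantioselectively; the closest known reactions are Ir–P,N hydrogenation of tetrasubstituted alkenes and Ru/Rh hydrogenation of β-substituted butenolides.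

**Step 2**
Reactants: 2
Product: 3, (2S,3R)-4-hydroxy-N-methoxy-N,2,3-trimethylbutanamide
Conditions: MeNH(OMe)·HCl, Me3Al, CH2Cl2, 0 °C → rt
Reagents that add atoms: N,O-dimethylhydroxylamine, CNOC
Why: Me3Al-mediated aminolysis of the lactone (Weinreb amide formation) opens the ring without touching the stereocenters.

**Step 3**
Reactants: 3
Product: 4, (2S,3R)-N-methoxy-N,2,3-trimethyl-4-oxobutanamide
Conditions: Dess–Martin periodinane, NaHCO3, CH2Cl2, 0 °C → rt, 1 h; used immediately
Reagents that add atoms: none
Why: Buffered Dess–Martin oxidation converts the primary alcohol to the aldehyde with minimal α-epimerization, and the Weinreb amide is inert.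

**Step 4**
Reactants: 4; 5, 4-bromo-1,2-dimethoxybenzene (used as its Grignard reagent, made in situ with Mg)
Product: 6, (2S,3R)-4-(3,4-dimethoxyphenyl)-4-hydroxy-N-methoxy-N,2,3-trimethylbutanamide (C4 epimeric mixture)
Conditions: ArMgBr (1.1 equiv, from 5 + Mg, THF, reflux), THF, −78 °C, 1 h; quench with sat. NH4Cl at −78 °C
Reagents that add atoms: 3,4-dimethoxyphenylmagnesium bromide, COc1ccc([Mg]Br)cc1OC
Why: Grignard addition to the aldehyde is much faster than to the Weinreb amide at −78 °C; the new carbinol stereocenter is destroyed later by ionization.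

**Step 5**
Reactants: 7, 5-bromo-2-methoxyphenol
Product: 8, 2-(benzyloxy)-4-bromo-1-methoxybenzene
Conditions: BnBr, K2CO3, DMF, 60 °C, 4 h
Reagents that add atoms: benzyl bromide, BrCc1ccccc1
Why: Williamson ether synthesis protects the phenol; Br sits para to OMe and meta to OBn, which fixes the ring-A substitution pattern.

**Step 6**
Reactants: 6; 8 (converted in situ to the aryllithium)
Product: 9, (2S,3R)-1-[3-(benzyloxy)-4-methoxyphenyl]-4-(3,4-dimethoxyphenyl)-4-hydroxy-2,3-dimethylbutan-1-one (C4 epimeric mixture; partly as the cyclic lactol)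
Conditions: 8 + n-BuLi, THF, −78 °C, 15 min; then 6 (1 equiv, 3 equiv ArLi in total), −78 → 0 °C; NH4Cl
Reagents that add atoms: 3-benzyloxy-4-methoxyphenyllithium, COc1ccc([Li])cc1OCc1ccccc1
Why: Weinreb ketone synthesis gives the aryl ketone through a stable chelated tetrahedral intermediate, so there is no over-addition and no α-epimerization; the first equivalent of ArLi just deprotonates the OH.

**Step 7**
Reactants: 9
Product: 10, (2S,3S,4R)-7-(benzyloxy)-4-(3,4-dimethoxyphenyl)-6-methoxy-2,3-dimethyl-3,4-dihydronaphthalen-1(2H)-one
Conditions: TfOH (5 mol %), HFIP/CH2Cl2 (1:1), 0 °C, 20 min; then Et3N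
Reagents that add atoms: none (loses H2O)
Why: Intramolecular Friedel–Crafts cyclialkylation of the diarylmethyl cation onto the ring-A carbon para to OBn and ortho to the acyl group; ring closure places the 4-aryl group trans to the 3-Me, which sets C4, and C2 and C3 are untouched.

**Step 8**
Reactants: 10
Product: 11, schisandrone, (2S,3S,4R)-4-(3,4-dimethoxyphenyl)-7-hydroxy-6-methoxy-2,3-dimethyl-3,4-dihydronaphthalen-1(2H)-one
Conditions: H2 (1 atm), 10% Pd/C, EtOAc, rt, 2 h
Reagents that add atoms: hydrogen, [H][H]
Why: Catalytic hydrogenolysis removes the O-benzyl group (toluene is lost) and leaves the aryl ketone, OMe groups and all three stereocenters intact.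

## Compound list
1 | 3,4-dimethylfuran-2(5H)-one | CC1=C(C)C(=O)OC1 | starting material
2 | (3S,4R)-3,4-dimethyloxolan-2-one | O=C1OC[C@H](C)[C@@H]1C | intermediate
3 | (2S,3R)-4-hydroxy-N-methoxy-N,2,3-trimethylbutanamide | OC[C@H](C)[C@@H](C(=O)N(C)OC)C | intermediate
4 | (2S,3R)-N-methoxy-N,2,3-trimethyl-4-oxobutanamide | O=C[C@H](C)[C@@H](C(=O)N(C)OC)C | intermediate
5 | 4-bromo-1,2-dimethoxybenzene | COc1ccc(Br)cc1OC | starting material
6 | (2S,3R)-4-(3,4-dimethoxyphenyl)-4-hydroxy-N-methoxy-N,2,3-trimethylbutanamide (C4 epimer mixture) | COc1ccc(cc1OC)C(O)[C@H](C)[C@@H](C(=O)N(C)OC)C | intermediate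
7 | 5-bromo-2-methoxyphenol | COc1ccc(Br)cc1O | starting material
8 | 2-(benzyloxy)-4-bromo-1-methoxybenzene | COc1ccc(Br)cc1OCc1ccccc1 | intermediate
9 | (2S,3R)-1-[3-(benzyloxy)-4-methoxyphenyl]-4-(3,4-dimethoxyphenyl)-4-hydroxy-2,3-dimethylbutan-1-one (C4 epimer mixture) | COc1ccc(cc1OC)C(O)[C@H](C)[C@@H](C(=O)c1ccc(OC)c(OCc2ccccc2)c1)C | intermediate
10 | (2S,3S,4R)-7-(benzyloxy)-4-(3,4-dimethoxyphenyl)-6-methoxy-2,3-dimethyl-3,4-dihydronaphthalen-1(2H)-one | COc1cc2c(cc1OCc1ccccc1)C(=O)[C@@H](C)[C@@H](C)[C@@H]2c1ccc(OC)c(OC)c1 | intermediate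
11 | schisandrone, (2S,3S,4R)-4-(3,4-dimethoxyphenyl)-7-hydroxy-6-methoxy-2,3-dimethyl-3,4-dihydronaphthalen-1(2H)-one | COc1cc2c(cc1O)C(=O)[C@@H](C)[C@@H](C)[C@@H]2c1ccc(OC)c(OC)c1 | target

## Totals
Total steps: 8 (7 on the main line plus the benzylation of the aryl bromide).
Longest linear sequence: 7 steps (1 → 2 → 3 → 4 → 6 → 9 → 10 → 11).

## Three steps most likely to fail
1. **Step 1 (proposed new asymmetric hydrogenation).** The all-alkyl tetrasubstituted butenolide may be unreactive or give low ee.
   Fallback (known chemistry, different approach): hydrogenate 2,3-dimethylmaleic anhydride (H2, Pd/C) to the meso-cis-succinic anhydride. Desymmetrize it by cinchona-alkaloid-catalyzed methanolysis to the half-ester. Reduce the acid selectively with BH3·SMe2 and lactonize with cat. TsOH to give 2.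
2. **Step 7 (cyclialkylation).** The acylated ring A is a weak nucleophile, and acid may epimerize C2 toward the all-trans isomer or give a poor C4 dr.
   Fallback (different approach): reduce the ketone of 9 to the C1 carbinol and protect it as a TBS ether, so there is no enolizable center. Carry out the acid cyclialkylation on the more nucleophilic ring A, then remove the TBS group and oxidize C1 with Dess–Martin periodinane.
3. **Step 6 (ArLi addition to the hydroxy Weinreb amide).** Competing α-deprotonation, lactonization or low conversion are possible.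
   Fallback (different approach): protect the C4 OH as a methyl ether, hydrolyze the Weinreb amide to the acid, and form the aryl ketone by Pd-catalyzed coupling of the thioester with 3-benzyloxy-4-methoxyphenylboronic acid. The ether is ionized directly in Step 7 with a Lewis acid.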